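All runs are simulated on assumed constants, noise included.

Sunday's run levelled off higher than Tuesday's, at 36.0% from 15.0 h on against 29.1%, and I began from that gap.

| flask | solid substrate | reagent | temperature | remark | time |
|---|---|---|---|---|---|
| Tuesday's | 0.020 M | 1.3 equiv | 25 °C | the very flask that is asked about, followed so far |  |
| Sunday's | 0.010 M | 1.3 equiv | 10 °C | run made earlier |  |
| flask | 0.020 M | 1.30 equiv | 25 °C |  | 25 h |

- Tuesday's (time / h: target / %): 4.00: 29.2; 8.00: 27.2; 10.0: 29.2; 15.0: 30.2; 20.0: 29.3; 25.0: 29.5
- Sunday's (time / h: target / %): 3.00: 40.3; 8.00: 37.4; 15.0: 36.2; 20.0: 35.6; 30.0: 36.3; 40.0: 36.0; 48.0: 35.8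

(readings scatter by 1 percentage point)

- gamma: at 25 h raise the temperature by 20 K, then wait 25 h
- theta: at 25 h add reagent, 50.0% of the amount charged, then wait 25 h
- eta: change nothing and wait 25 h more

- in percentages every species weighs as the solid substrate in it: one side product counts as two
- for target the solid product is counted in
- as a solid, counted per litre of solution: solid substrate, solid product
- the volume of additions can be left aside
- steps thought possible: solid substrate <-> dissolved substrate; solid substrate + target -> side product; solid product <-> target; target <-> isomer of the product; dissolved substrate + reagent <-> target
- at the start none of the solid substrate is in solution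

- target, in percent of the solid substrate first charged, at 25 h
- which option adds most target ("none" when 2 percentage points or less is all one gets) (gamma / theta / eta / none)
- target present, in percent of the solid substrate first charged, after gamma
- target present, in percent of the solid substrate first charged, after theta

Tuesday's target lay flat from 4.00 h on, give or take its scatter, so I expected nothing from eta and took 29.1% for now. I read Tuesday's level as the set point of a reversible step with both partners still present, like a tank whose inflow equals its outflow. For dissolved substrate + reagent <-> target, equal rates both ways hold the ratio Q = [target]/([dissolved substrate][reagent]) constant at one temperature. I counted the substrate not in target as dissolved, a crude lump that hides isomer and side product, which left 70.9% of the substrate and 1.01 equiv of reagent free. That gave 20.3 /M. This Q, an apparent equilibrium constant, target over the product of its two partners at the set point, is what I carried.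

With y the fraction in target, c the substrate charge and e the equivalents of reagent, y = Qc(1 − y)(e − y), and the smaller root of this quadratic is the level. Here Qc was 0.407. Theta raised e to 1.95, and the root gave 38.8%, a gain of 9.7 percentage points against a margin of 2 points.

Sunday's colder readings gave 59.8 /M, larger than Tuesday's, so I expected gamma to lower the level. I chose theta.

The forecast gave 29.2% now, 25% after gamma, 29.7% after theta and none as best, holding that “Extra reagent then has little to act on”.

The flask gave 28.2% now, 35.1% after theta and 13.7% after gamma, with theta best, so my theta figure stood 3.7 points high.

    solid substrate ⇌ dissolved substrate, rate k1*(cs1 - [dissolved substrate]) while solid is left; crystals form when [dissolved substrate] > cs1 (solubility = 11.0 mM, k = 0.0533 /min)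
    solid substrate + target → side product (k = 0.835 /M/min, Ea = 66.0 kJ/mol)
    solid product ⇌ target, rate k3*(cs3 - [target]) while solid is left; crystals form when [target] > cs3 (solubility = 9.80 mM, k = 1.04 /min)
    target ⇌ isomer of the product (K = 0.630, k = 0.0155 /min, Ea = 84.0 kJ/mol, ΔH = 8.00 kJ/mol)
    dissolved substrate + reagent ⇌ target (K = 43.0 /M, k = 7.37 /M/min, Ea = 66.0 kJ/mol, ΔH = −47.0 kJ/mol)
    (constants at 25 °C)

The neighbouring flask was this flask with 0.780 equiv of reagent, its substrate charge, temperature and time unchanged. I put Tuesday's Q into the same root with that e, and it gave 19.3%. At 25.0 h that neighbour stood at 18.9% target, beside 11.9% isomer and 14.1% side product, with 51% of its reagent still unbound.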